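The runs are calculated for substances that don't exist.

If the two substrate peaks have come apart when you take over this bench, it is no fault: the product peak I read is left-handed, yet right-handed substrate falls as well.

| flask | left-handed substrate | right-handed substrate | solid reagent | precatalyst | remark | time |
|---|---|---|---|---|---|---|
| violet | 0.25 M | 0.25 M | 0.95 M | 3.8 mM | run made earlier |  |
| red | 0.57 M | 0.57 M | 0.95 M | 3.8 mM | run made earlier |  |
| ochre | 0.38 M | 0.38 M | 1.9 M | 3.8 mM | run made earlier |  |
| alpha | 0.38 M | 0.38 M | 0.950 M | 3.8 mM |  | 4.0 h |
| theta | 0.38 M | 0.38 M | 0.950 M | 3.8 mM |  | 12 h |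

| run | time / h | right-handed substrate / % | left-handed substrate / % | left-handed product / % |
|---|---|---|---|---|
| violet | 0.250 | 49.2 | 50.1 | 1.3 |
| violet | 0.500 | 49.7 | 48.3 | 1.8 |
| violet | 0.833 | 49.4 | 46.2 | 4.9 |
| violet | 1.50 | 47.3 | 39.2 | 14.0 |
| violet | 3.00 | 39.3 | 22.0 | 36.6 |
| red | 0.667 | 50.0 | 46.9 | 3.1 |
| red | 1.33 | 47.7 | 40.1 | 11.2 |
| red | 2.00 | 45.0 | 32.5 | 20.5 |
| red | 2.50 | 42.7 | 28.1 | 28.0 |
| red | 3.00 | 39.4 | 24.0 | 35.6 |
| ochre | 0.250 | 50.0 | 49.8 | 1.5 |
| ochre | 0.833 | 49.4 | 46.0 | 4.8 |
| ochre | 1.33 | 48.7 | 39.6 | 11.0 |
| ochre | 2.50 | 42.1 | 27.3 | 29.0 |
| ochre | 3.00 | 38.9 | 23.6 | 36.2 |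

(each reading ± 0.5 percentage points)

* the flask that ends with the higher excess of right-handed substrate over left-handed substrate among what is left of the two, or "neither" when 2 percentage points or less lies between them (alpha / theta / neither)
* excess of right-handed substrate over left-handed substrate among what is left of the two at the end, alpha
* excess of right-handed substrate over left-handed substrate among what is left of the two at the end, theta

- catalyst is single-handed; left-handed substrate and right-handed substrate are mirror images of each other, charged as a racemate, each of them at the stated concentration
- given per volume of solution although it is solid: solid reagent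
- at the start none of the solid reagent is in solution
- an excess is the difference of the two amounts in percent of their sum
- an excess is below zero if the other one leads

In the violet run, between 1.50 h and 3.00 h, right-handed substrate loses 8 percentage points while leading left-handed substrate by 13 points on average. I read that loss as racemisation, with a rate constant of about 0.420 h⁻¹. Since each form turns into the other, a gap between them closes at twice that rate, so I carry the excess half-life, the time in which racemisation halves the excess once consumption has stopped: 0.825 h. This is shorter than alpha's 4.0 h and much shorter than theta's 12 h, so I expect the excess in each flask to be a running balance between left-handed consumption and racemisation. The ochre run stands at 24.5% at 3.00 h, and I expect alpha above that and theta higher still. Please add no solid reagent: ochre with 1.9 M shows 36.2% of left-handed product at that time and violet with 0.95 M shows 36.6%, though these two runs also differ in their substrate charge.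

The forecast says theta, with 32% for alpha and 46% for theta, on the view that “it racemises to left-handed substrate, which then reacts (dynamic kinetic resolution)”. My half-life gives that direction but not those numbers.

Alpha ends at 32.1% and theta at 44.3%, so theta leads and the forecast holds, the difference in time being the main reason: theta's excess is 44.3% with its own time and 32.1% without that difference. Between the two ends lie 9.69 of my half-lives, and theta has reached its balance, since 120 h gives 44.8%. Theta also holds 6.62% of right-handed product, yet removing the step that makes it moves the excess from 44.3% to 45.6%.

    solid reagent ⇌ partner, rate k1*(cs1 - [partner]) while solid is left; crystals form when [partner] > cs1 (solubility = 0.150 M, k = 0.00380 s⁻¹)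
    partner + catalyst + left-handed substrate → catalyst + left-handed product (k = 0.410 L² mol⁻² s⁻¹)
    partner + catalyst + right-handed substrate → catalyst + right-handed product (k = 0.0170 L² mol⁻² s⁻¹)
    partner + precatalyst → catalyst + spent reagent (k = 8.90 × 10⁻⁴ L mol⁻¹ s⁻¹)
    left-handed substrate ⇌ right-handed substrate (k = 1.00 × 10⁻⁴ s⁻¹)

A neighbour of theta with 0.38 M of solid reagent has 1.00 equiv to left-handed substrate, half of the two substrates together, so solid reagent is the limiting reagent; once reaction stalls in this neighbour, each further 0.825 h should halve its excess, and I expect it close to zero at 12 h rather than at theta's 44.3%. The computed flask ends at 0.212%, with solid reagent at 0% and [partner] at 3.91 × 10⁻⁵ M.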